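## The problem

The target 26 is a trans-1-aryl-1,2-dihydronaphthalene-2,3-dicarboxylic acid. A catechol ring A is fused to the partly saturated ring B, ring C hangs on C1, and O3' of ring C alone carries an (E)-2-aryloxy-3-(3,4-dihydroxyphenyl)acrylic acid (ring D). There are two stereocentres, C1 (R) and C2 (S), trans to each other. C1 is doubly benzylic with no acidifying neighbour and has to be set by an enantioselective reaction. C2 is alpha to a carboxyl and, once ring B exists, trans is the thermodynamic arrangement, so C1 can dictate C2 by equilibration. The molecule holds three oxidisable catechol-type rings, an enol ether whose E geometry (ring D cis to its own carboxyl) is the less stable one, and a C3=C4 bond that can migrate or be lost by aromatisation of ring B. Hydrogenolysis and long exposure of the free polyphenol to strong acid or base are therefore excluded. Five phenolic oxygens must be told apart, because only O3' bears the side chain. The feature that invites a late benzannulation is ring A itself: C5 and C8 carry hydrogen, C6 and C7 carry oxygen, and C4a and C8a are bridged by C1–C4. This is the retron of a [2+2+2] cocyclisation of two terminal alkynes (C4a≡C5 and C8a≡C8), tethered through C1–C4, with a symmetric two-carbon unit whose substituents are oxygen equivalents.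

## Retrosynthesis

**Ethers and esters last.** The final cuts are the three O–benzyl bonds of 25 and the three ester O–methyl bonds of 24, leading back from 26. Benzyl is preferred to methyl on the phenols because it can be removed by a Lewis acid with a cation trap at −78 °C. That avoids hydrogen, which would reduce C3=C4 and the enol ether, and avoids warm acid that could turn the E-enol ether into its more stable isomer. The esters go first, so the fully free polyphenol never meets base. Only chemoselectivity is asked of these steps.

**Ring A oxygens from boron.** The C6–O and C7–O bonds of 24 are traced to the two C–B bonds of 23. Keeping boron this long means ring A never needs a protecting group and O3' is the only free hydroxyl when the side chain is attached. Oxidising early and capping the catechol would cost two steps and add two ethers to the final cleavage. The oxidation has to spare two enoates and an enol ether.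

**The enol ether.** The side-chain C=C of 23 is cut to phosphonate 21 and aldehyde 22. The O3'–C bond of 21 is cut to phenol 18 and diazophosphonate 20, which is one diazo transfer from 19. The E isomer needed has ring D cis to the ester, which is the kinetic, ester-cis alkene, so a bis(trifluoroethyl) phosphonate is built in from the start. Vinylation of the phenol or addition to an arylpropiolate would tend to give the other regiochemistry or the thermodynamic geometry. The O–H insertion needs a single free hydroxyl, which 18 offers.

**C2.** Compound 18 is the trans epimer within 17; the bond concerned is C2–H. No open-chain intermediate gives a dependable bias at C2, whereas ring B strongly prefers the trans-diaxial arrangement. C2 is therefore left unassigned up to 17 and then equilibrated. The base must reach the extended enolate without moving the double bond.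

**Rings A and B together.** Compound 17 is cut through C5–C6, C7–C8 and C4a–C8a to the ene-diyne 15 and the diborylalkyne 16. Against the usual cuts of ring B next to C1 (C1–C8a or C1–C2), this removes both carbocycles at once and leaves C1 as a propargylic, benzylic CH in an open chain. It also delivers the C6 and C7 substituents as boron, orthogonal to every oxygen present. The precursor has no ring and one secure stereocentre. Its only design constraint is the alkene geometry: C2 and the C4 alkyne must be cis, which is the normal outcome of an alkylidene succinate synthesis. The forward reaction must favour cross- over homo-cyclotrimerisation.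

**The enyne.** Compound 15 comes from 14 by loss of three silyl groups, and 14 from acid 13 by esterification. The C3=C4 bond of 13 is cut to succinate 10 and ynal 11 (Stobbe condensation). A phosphonate olefination at C3 would need a 2-phosphonosuccinate carrying the C1 substituent; making it by enolate alkylation with an alpha-halophosphonoacetate would be defeated by halogen transfer and proton exchange. The Stobbe route uses only the methylene acidity of 10, and only the methylene aldolate can eliminate, which settles the regiochemistry.

**C2–C3.** Succinate 10 is cut between C2 and C3 to the Meldrum's acid adduct 6 and bromoacetate 7, by way of the quaternary compound 8, whose methanolysis and decarboxylation leave the C2 ester. Alkylating the very acidic 6 is more reliable than alkylating a beta-branched ester enolate. The price, an uncontrolled C2, is the one already accepted.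

**C1.** The C1–C(sp) bond of 6 is cut to arylidene 4 and silylacetylene 5 (enantioselective conjugate alkynylation). Compound 4 is cut to aldehyde 2 and Meldrum's acid 3 (Knoevenagel), and 2 is the silyl ether of phenol 1. A silyl ether is chosen for O3' so that one fluoride treatment (14 to 15) frees both alkynes and the one phenol that is to be functionalised.

## Roads not taken

**Alternative 1:** The cut runs through C1–C2 and C3–C4 of ring B. Irradiation of the diarylmethane aldehyde A1 would give a hydroxy-o-quinodimethane spanning C1 and C4, trapped by dimethyl fumarate A2 in a Diels–Alder reaction to give tetralin A3. Dehydration across C3–C4 would follow.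
- Merits: two C–C bonds, ring B and the relative configuration of C1–C3 arise in one step, from an aldehyde a few steps from simple aromatics. The ring system would probably be reached in about half the steps of the chosen plan.
- Weak points: no stereocentre exists before the cycloaddition, so the absolute configuration must come from a chiral Lewis acid or an auxiliary on the dienophile. For a photoenol bearing an aryl group on its reacting terminus this is not secured, and racemic A3 would need resolution. The C1/C2 relationship also depends on the aryl group sitting outward in the photoenol and on endo selection. Ring A arrives as a dimethyl ether, whose cleavage would have to be carried out next to the E-enol ether.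
- Comparison: this road is shorter and uses cheaper materials. The chosen plan offers instead a C1 centre fixed by a catalytic asymmetric reaction on its established substrate class, and ring A oxygens that come from C–B bonds and never need protection.

**Alternative 2:** The cut is C1–C2 alone. A para-quinone methide A4 is generated at C1 of a tethered (E)-arylidene succinate, and its C2 dienolate adds in a 6-exo-trig vinylogous conjugate addition, giving A5 on rearomatisation.
- Merits: the closure mirrors the likely biogenesis, the arylidene succinate is assembled convergently by condensations, the trans product is expected, and no metal is needed for ring formation.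
- Weak points: the quinone methide requires the free phenol at C4', so the closure liberates O4', while the side chain belongs on O3'. A protecting-group exchange would follow. C1 is created from a planar electrophile, so enantiocontrol would need a chiral catalyst to organise an intramolecular ester dienolate and quinone methide, a pairing with little precedent. The quinone methide must also be generated next to an electron-rich styrene.
- Comparison: it reaches ring B in fewer steps. The chosen plan sets C1 before any ring is closed and has the correct phenol differentiated from the first step.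

**Alternative 3:** The cut is C4–C4a. Precursor A6 carries two identical aryl groups on C1 and a hydroxymethylene carbon (C4) on C3. Acid-promoted cyclodehydration lets one aryl group attack C4 para to its benzyloxy group, giving A7, and C1 becomes stereogenic by selection between diastereotopic aryl groups under the influence of C2.
- Merits: the symmetric diarylmethyl unit is easy to install, only C2 needs an asymmetric step, and the ring closure is classical. It is probably the shortest way to the dihydronaphthalene.
- Weak points: the controlling centre C2 is alpha to an ester and next to an enolisable formyl ester, so it may scramble under the acid before it has exerted control. The 1,2-induction between diastereotopic aryl groups is likely to be modest. Most seriously, rings A and C end with the same benzyloxy/methoxy pattern, so O7 and O3' cannot be distinguished when O3' alone must be freed for the enol ether.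
- Comparison: it is better on step count. The chosen plan has five phenolic oxygens that are distinct by construction (two as boron, one as silyl ether, the rest as benzyl ethers) and a C1 centre that does not depend on an epimerisable neighbour.

Key step: step 9

## Route

Atom numbers (C1–C8a, primes for ring C) are those of the target throughout. Bpin is 4,4,5,5-tetramethyl-1,3,2-dioxaborolan-2-yl.

Remark 1: 4-(benzyloxy)-3-hydroxybenzaldehyde (1) is taken to be a catalogue compound.

Remark 2: the ligand antipode written in step 3 is taken to be the one that delivers (R)-6; the sense of induction is to be confirmed on the first batch and the mirror-image ligand used if it proves opposite.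

Step 1
Reactants: 1 4-(benzyloxy)-3-hydroxybenzaldehyde
Product: 2 4-(benzyloxy)-3-[(triisopropylsilyl)oxy]benzaldehyde
Conditions: iPr3SiCl, imidazole, DMF, rt
Reagents that add atoms: triisopropylsilyl chloride, CC(C)[Si](Cl)(C(C)C)C(C)C
Why: Silylation of the phenol. The bulky silyl ether should survive carbonate, hot methanol/pyridine and amide base, and it falls together with the alkynyl silanes in step 8.

Step 2
Reactants: 2 4-(benzyloxy)-3-[(triisopropylsilyl)oxy]benzaldehyde; 3 Meldrum's acid
Product: 4 5-{4-(benzyloxy)-3-[(triisopropylsilyl)oxy]benzylidene}-2,2-dimethyl-1,3-dioxane-4,6-dione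
Conditions: pyrrolidinium acetate (10 mol %), PhMe, rt
Reagents that add atoms: none
Why: Knoevenagel condensation. The doubly activated methylene condenses at room temperature and gives the acceptor in which C1=C2 is activated by two carbonyl groups.

Step 3
Reactants: 4 arylidene Meldrum's acid; 5 (trimethylsilyl)acetylene
Product: 6 5-[(1R)-1-{4-(benzyloxy)-3-[(triisopropylsilyl)oxy]phenyl}-3-(trimethylsilyl)prop-2-yn-1-yl]-2,2-dimethyl-1,3-dioxane-4,6-dione
Conditions: Rh(acac)(C2H4)2 (5 mol %), (S)-3,5-xylyl-MeO-BIPHEP (6 mol %), 5 (excess), dioxane, rt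
Reagents that add atoms: none
Why: Rhodium-catalysed enantioselective conjugate alkynylation of a benzylidene Meldrum's acid. An alkynyl complex of monovalent rhodium adds to C1, the chiral bisphosphine selects the enantioface and so sets C1, and the rhodium enolate is protonated by the alkyne. The excess of 5 limits alkyne dimerisation.

Step 4
Reactants: 6 Meldrum's acid adduct; 7 methyl bromoacetate
Product: 8 methyl 2-{5-[(1S)-1-{4-(benzyloxy)-3-[(triisopropylsilyl)oxy]phenyl}-3-(trimethylsilyl)prop-2-yn-1-yl]-2,2-dimethyl-4,6-dioxo-1,3-dioxan-5-yl}acetate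
Conditions: K2CO3, DMF, 0 °C to rt
Reagents that add atoms: none
Why: SN2 C-alkylation of the acidic 5-monosubstituted Meldrum's acid forms C2–C3 and brings in C3 with its carboxyl. C1 is untouched; its descriptor changes only because the priorities change.

Step 5
Reactants: 8 quaternary Meldrum's acid
Product: 10 dimethyl 2-[(1R)-1-{4-(benzyloxy)-3-[(triisopropylsilyl)oxy]phenyl}-3-(trimethylsilyl)prop-2-yn-1-yl]butanedioate (both epimers at the succinate methine C2), via malonic half-ester 9 (not isolated)
Conditions: MeOH/pyridine (4:1), 90 °C, sealed tube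
Reagents that add atoms: methanol, CO
Why: Methanolysis of the non-enolisable dioxanedione with loss of acetone, then thermal decarboxylation of the malonic half-ester. C2 becomes stereogenic without control, which is accepted because step 10 sets it.

Step 6
Reactants: 10 succinate diester; 11 3-(trimethylsilyl)prop-2-ynal
Product: 13 (3E)-3-(methoxycarbonyl)-6-(trimethylsilyl)-2-[(1R)-1-{4-(benzyloxy)-3-[(triisopropylsilyl)oxy]phenyl}-3-(trimethylsilyl)prop-2-yn-1-yl]hex-3-en-5-ynoic acid (both C2 epimers), via paraconic lactone 12 (not isolated)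
Conditions: LiN(iPr)2 (1.3 equiv), THF, −78 °C; 11, −78 °C to rt; 1 M HCl
Reagents that add atoms: none
Why: Stobbe condensation: the methylene enolate adds to the ynal, the aldolate lactonises onto the C2 ester, and E1cB opening gives the half-ester with C3=C4. Only the methylene aldolate can eliminate, which funnels the regiochemistry. The elimination should place the alkyne trans to the C3 ester (E), that is, cis to C2.

Step 7
Reactants: 13 Stobbe half-ester
Product: 14 dimethyl (2E)-2-[3-(trimethylsilyl)prop-2-yn-1-ylidene]-3-[(1R)-1-{4-(benzyloxy)-3-[(triisopropylsilyl)oxy]phenyl}-3-(trimethylsilyl)prop-2-yn-1-yl]butanedioate (both epimers at the succinate methine)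
Conditions: Me3SiCHN2, PhMe/MeOH (3:1), 0 °C
Reagents that add atoms: (trimethylsilyl)diazomethane, C[Si](C)(C)C=[N+]=[N-]
Why: Esterification of the carboxylic acid under neutral conditions that leave the silyl groups, the enyne and C1 alone.

Step 8
Reactants: 14 bis-silylated ene-diyne diester
Product: 15 dimethyl (2E)-2-(prop-2-yn-1-ylidene)-3-[(1S)-1-[4-(benzyloxy)-3-hydroxyphenyl]prop-2-yn-1-yl]butanedioate (both epimers at the succinate methine)
Conditions: Bu4NF (3.5 equiv), AcOH (3.5 equiv), THF, 0 °C to rt
Reagents that add atoms: none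
Why: Fluoride-mediated desilylation cleaves both C(sp)–Si bonds and the aryl O–Si bond. The acetic acid buffer suppresses propargyl-to-allenyl isomerisation at C1 and conjugate addition to the enyne ester.

Step 9
Reactants: 15 ene-1,7-diyne diester; 16 bis(pinacolatoboryl)acetylene
Product: 17 dimethyl (1R)-1-[4-(benzyloxy)-3-hydroxyphenyl]-6,7-bis(Bpin)-1,2-dihydronaphthalene-2,3-dicarboxylate (both C2 epimers)
Conditions: CpCo(CO)2 (20 mol %), 16 (3 equiv), PhMe, 110 °C, hν (tungsten lamp), 15 added by syringe pump over 8 h
Reagents that add atoms: none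
Why: Loss of CO from CpCo(CO)2 under heat and light frees the CpCo fragment (monovalent cobalt), which binds both alkynes of 15 and couples them oxidatively to a cobaltacyclopentadiene (trivalent cobalt); this forms C4a–C8a and closes ring B as a six-membered ring annulated to the metallacycle, a closure made possible by the E geometry of C3=C4 that holds C2 and the C4 alkyne cis. Coordination and insertion of 16 then form C5–C6 and C7–C8, and reductive elimination releases ring A as an arene and returns monovalent cobalt. The closest known reaction type is the CpCo-mediated cocyclisation of alpha,omega-diynes with silyl-, boryl- and diboryl-alkynes to fused arenes. No stereocentre is formed: C1 and C2 are sp3 carbons outside the reacting pi-system, C1 is carried through unchanged and C2 remains a mixture. The step needs chemoselectivity for cross- over homo-cyclotrimerisation, which slow addition of 15 to an excess of 16 should secure, since the bulk of 16 slows its own trimerisation. Because 16 is symmetric there is no regiochemical question, and the two C–B bonds arrive on C6 and C7 as masked hydroxyls. The phenol, the esters and the benzyl ether should be spectators towards low-valent cobalt.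

Step 10
Reactants: 17 dihydronaphthalene diester as C2 epimers
Product: 18 dimethyl (1R,2S)-1-[4-(benzyloxy)-3-hydroxyphenyl]-6,7-bis(Bpin)-1,2-dihydronaphthalene-2,3-dicarboxylate (trans)
Conditions: DBU (1.5 equiv), PhMe, rt, argon
Reagents that add atoms: none
Why: Base-mediated epimerisation through the extended ester enolate at C2. The trans isomer, with the C1 aryl group pseudoaxial away from H8 and the C2 ester pseudoaxial on the other face, is the thermodynamic sink, so C1 (R) dictates C2 (S). Argon excludes oxidative aromatisation of the enolate.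

Step 11
Reactants: 19 methyl 2-[bis(2,2,2-trifluoroethoxy)phosphoryl]acetate
Product: 20 methyl 2-[bis(2,2,2-trifluoroethoxy)phosphoryl]-2-diazoacetate
Conditions: 4-acetamidobenzenesulfonyl azide, Et3N, MeCN, 0 °C to rt
Reagents that add atoms: 4-acetamidobenzenesulfonyl azide, CC(=O)Nc1ccc(cc1)S(=O)(=O)N=[N+]=[N-]
Why: Regitz diazo transfer to the active methylene between phosphoryl and ester groups.

Step 12
Reactants: 18 trans phenol; 20 diazophosphonoacetate
Product: 21 dimethyl (1R,2S)-1-[4-(benzyloxy)-3-{1-[bis(2,2,2-trifluoroethoxy)phosphoryl]-2-methoxy-2-oxoethoxy}phenyl]-6,7-bis(Bpin)-1,2-dihydronaphthalene-2,3-dicarboxylate (both epimers at the phosphonate carbon)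
Conditions: Rh2(OAc)4 (2 mol %), PhMe, 80 °C, 20 added slowly
Reagents that add atoms: none
Why: Rhodium-carbenoid O–H insertion: the acetate of divalent rhodium turns 20 into an electrophilic carbenoid, which is captured by the only O–H bond (O3') through an oxonium ylide and proton shift. The acceptor-substituted carbenoid should spare the aryl boronates and the electron-poor alkene. The new stereocentre is destroyed in step 13.

Step 13
Reactants: 21 aryloxy phosphonate; 22 3,4-bis(benzyloxy)benzaldehyde
Product: 23 dimethyl (1R,2S)-1-[4-(benzyloxy)-3-{[(1E)-2-[3,4-bis(benzyloxy)phenyl]-1-(methoxycarbonyl)ethenyl]oxy}phenyl]-6,7-bis(Bpin)-1,2-dihydronaphthalene-2,3-dicarboxylate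
Conditions: KN(SiMe3)2 (1.0 equiv), 18-crown-6, THF, −78 °C; 22, −78 to −40 °C
Reagents that add atoms: none
Why: Still–Gennari variant of the Horner–Wadsworth–Emmons reaction. With trifluoroethyl phosphonate esters and a dissociated potassium ion, addition is irreversible and elimination fast, so the kinetic alkene with the ester cis to the incoming aryl group should form, which here is the E-enol ether. One equivalent of base goes to the much more acidic phosphonate C–H and leaves C2 alone.

Step 14
Reactants: 23 bis-boronate triester
Product: 24 dimethyl (1R,2S)-1-[4-(benzyloxy)-3-{[(1E)-2-[3,4-bis(benzyloxy)phenyl]-1-(methoxycarbonyl)ethenyl]oxy}phenyl]-6,7-dihydroxy-1,2-dihydronaphthalene-2,3-dicarboxylate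
Conditions: NaBO3·4H2O, THF/H2O (1:1), 0 °C to rt, argon
Reagents that add atoms: sodium perborate, [Na+].[Na+].O[B-]1(O)OO[B-](O)(O)OO1
Why: Oxidation of aryl boronates: the peroxoborate adds to boron, the aryl group migrates from boron to oxygen, and hydrolysis frees the phenol; both C–B bonds react to give the C6/C7 catechol. The reagent is mild and only weakly basic, which should spare the enoates, the enol ether and C2.

Step 15
Reactants: 24 catechol triester
Product: 25 (1R,2S)-1-[4-(benzyloxy)-3-{[(1E)-2-[3,4-bis(benzyloxy)phenyl]-1-carboxyethenyl]oxy}phenyl]-6,7-dihydroxy-1,2-dihydronaphthalene-2,3-dicarboxylic acid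
Conditions: LiOH, THF/MeOH/H2O (degassed), rt to 40 °C, argon; then 1 M HCl
Reagents that add atoms: lithium hydroxide, [Li+].[OH-]
Why: Saponification of the three methyl esters. The trans C1/C2 arrangement is the thermodynamic one, so hydroxide cannot erode it; benzyl ethers mask three of the five phenols and degassing protects the ring A catechol.

Step 16
Reactants: 25 tribenzyl triacid
Product: 26 (1R,2S)-1-[3-{[(1E)-1-carboxy-2-(3,4-dihydroxyphenyl)ethenyl]oxy}-4-hydroxyphenyl]-6,7-dihydroxy-1,2-dihydronaphthalene-2,3-dicarboxylic acid
Conditions: BCl3 (1 M in CH2Cl2), C6HMe5, CH2Cl2, −78 °C; then H2O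
Reagents that add atoms: none
Why: Lewis-acid debenzylation with a cation scavenger: BCl3 activates each benzyl ether and the benzyl cation is passed to pentamethylbenzene (Friedel–Crafts), not to the electron-rich rings. At −78 °C and without hydrogen, C3=C4 and the E-enol ether should be left as they are.

## Compound list

1 | 4-(benzyloxy)-3-hydroxybenzaldehyde | O=Cc1ccc(OCc2ccccc2)c(O)c1 | starting material
2 | 4-(benzyloxy)-3-[(triisopropylsilyl)oxy]benzaldehyde | O=Cc1ccc(OCc2ccccc2)c(O[Si](C(C)C)(C(C)C)C(C)C)c1 | intermediate
3 | Meldrum's acid (2,2-dimethyl-1,3-dioxane-4,6-dione) | CC1(C)OC(=O)CC(=O)O1 | starting material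
4 | 5-{4-(benzyloxy)-3-[(triisopropylsilyl)oxy]benzylidene}-2,2-dimethyl-1,3-dioxane-4,6-dione | CC1(C)OC(=O)C(=Cc2ccc(OCc3ccccc3)c(O[Si](C(C)C)(C(C)C)C(C)C)c2)C(=O)O1 | intermediate
5 | (trimethylsilyl)acetylene | C#C[Si](C)(C)C | starting material
6 | 5-[(1R)-1-{4-(benzyloxy)-3-[(triisopropylsilyl)oxy]phenyl}-3-(trimethylsilyl)prop-2-yn-1-yl]-2,2-dimethyl-1,3-dioxane-4,6-dione | C[Si](C)(C)C#C[C@@H](c1ccc(OCc2ccccc2)c(O[Si](C(C)C)(C(C)C)C(C)C)c1)C1C(=O)OC(C)(C)OC1=O | intermediate
7 | methyl bromoacetate | COC(=O)CBr | starting material
8 | methyl 2-{5-[(1S)-1-{4-(benzyloxy)-3-[(triisopropylsilyl)oxy]phenyl}-3-(trimethylsilyl)prop-2-yn-1-yl]-2,2-dimethyl-4,6-dioxo-1,3-dioxan-5-yl}acetate | C[Si](C)(C)C#C[C@@H](c1ccc(OCc2ccccc2)c(O[Si](C(C)C)(C(C)C)C(C)C)c1)C1(CC(=O)OC)C(=O)OC(C)(C)OC1=O | intermediate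
9 | 4-methoxy-2-(methoxycarbonyl)-4-oxo-2-[(1S)-1-{4-(benzyloxy)-3-[(triisopropylsilyl)oxy]phenyl}-3-(trimethylsilyl)prop-2-yn-1-yl]butanoic acid (both epimers at the quaternary carbon) | C[Si](C)(C)C#C[C@@H](c1ccc(OCc2ccccc2)c(O[Si](C(C)C)(C(C)C)C(C)C)c1)C(CC(=O)OC)(C(=O)O)C(=O)OC | intermediate (not isolated)
10 | dimethyl 2-[(1R)-1-{4-(benzyloxy)-3-[(triisopropylsilyl)oxy]phenyl}-3-(trimethylsilyl)prop-2-yn-1-yl]butanedioate (both epimers at the succinate methine) | C[Si](C)(C)C#C[C@@H](c1ccc(OCc2ccccc2)c(O[Si](C(C)C)(C(C)C)C(C)C)c1)C(CC(=O)OC)C(=O)OC | intermediate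
11 | 3-(trimethylsilyl)prop-2-ynal | C[Si](C)(C)C#CC=O | starting material
12 | methyl 5-oxo-4-[(1R)-1-{4-(benzyloxy)-3-[(triisopropylsilyl)oxy]phenyl}-3-(trimethylsilyl)prop-2-yn-1-yl]-2-[(trimethylsilyl)ethynyl]tetrahydrofuran-3-carboxylate (mixture of ring diastereomers) | C[Si](C)(C)C#C[C@@H](c1ccc(OCc2ccccc2)c(O[Si](C(C)C)(C(C)C)C(C)C)c1)C1C(C(=O)OC)C(C#C[Si](C)(C)C)OC1=O | intermediate (not isolated)
13 | (3E)-3-(methoxycarbonyl)-6-(trimethylsilyl)-2-[(1R)-1-{4-(benzyloxy)-3-[(triisopropylsilyl)oxy]phenyl}-3-(trimethylsilyl)prop-2-yn-1-yl]hex-3-en-5-ynoic acid (both C2 epimers) | C[Si](C)(C)C#C[C@@H](c1ccc(OCc2ccccc2)c(O[Si](C(C)C)(C(C)C)C(C)C)c1)C(C(=O)O)/C(C(=O)OC)=C\C#C[Si](C)(C)C | intermediate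
14 | dimethyl (2E)-2-[3-(trimethylsilyl)prop-2-yn-1-ylidene]-3-[(1R)-1-{4-(benzyloxy)-3-[(triisopropylsilyl)oxy]phenyl}-3-(trimethylsilyl)prop-2-yn-1-yl]butanedioate (both epimers at the succinate methine) | C[Si](C)(C)C#C[C@@H](c1ccc(OCc2ccccc2)c(O[Si](C(C)C)(C(C)C)C(C)C)c1)C(C(=O)OC)/C(C(=O)OC)=C\C#C[Si](C)(C)C | intermediate
15 | dimethyl (2E)-2-(prop-2-yn-1-ylidene)-3-[(1S)-1-[4-(benzyloxy)-3-hydroxyphenyl]prop-2-yn-1-yl]butanedioate (both epimers at the succinate methine) | C#C[C@@H](c1ccc(OCc2ccccc2)c(O)c1)C(C(=O)OC)/C(C(=O)OC)=C\C#C | intermediate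
16 | bis(pinacolatoboryl)acetylene [1,2-bis(4,4,5,5-tetramethyl-1,3,2-dioxaborolan-2-yl)ethyne] | CC1(C)OB(C#CB2OC(C)(C)C(C)(C)O2)OC1(C)C | starting material
17 | dimethyl (1R)-1-[4-(benzyloxy)-3-hydroxyphenyl]-6,7-bis(4,4,5,5-tetramethyl-1,3,2-dioxaborolan-2-yl)-1,2-dihydronaphthalene-2,3-dicarboxylate (both C2 epimers) | COC(=O)C1=Cc2cc(B3OC(C)(C)C(C)(C)O3)c(B3OC(C)(C)C(C)(C)O3)cc2[C@@H](c2ccc(OCc3ccccc3)c(O)c2)C1C(=O)OC | intermediate
18 | dimethyl (1R,2S)-1-[4-(benzyloxy)-3-hydroxyphenyl]-6,7-bis(4,4,5,5-tetramethyl-1,3,2-dioxaborolan-2-yl)-1,2-dihydronaphthalene-2,3-dicarboxylate (trans) | COC(=O)C1=Cc2cc(B3OC(C)(C)C(C)(C)O3)c(B3OC(C)(C)C(C)(C)O3)cc2[C@@H](c2ccc(OCc3ccccc3)c(O)c2)[C@@H]1C(=O)OC | intermediate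
19 | methyl 2-[bis(2,2,2-trifluoroethoxy)phosphoryl]acetate | COC(=O)CP(=O)(OCC(F)(F)F)OCC(F)(F)F | starting material
20 | methyl 2-[bis(2,2,2-trifluoroethoxy)phosphoryl]-2-diazoacetate | COC(=O)C(=[N+]=[N-])P(=O)(OCC(F)(F)F)OCC(F)(F)F | intermediate
21 | dimethyl (1R,2S)-1-[4-(benzyloxy)-3-{1-[bis(2,2,2-trifluoroethoxy)phosphoryl]-2-methoxy-2-oxoethoxy}phenyl]-6,7-bis(4,4,5,5-tetramethyl-1,3,2-dioxaborolan-2-yl)-1,2-dihydronaphthalene-2,3-dicarboxylate (both epimers at the phosphonate carbon) | COC(=O)C1=Cc2cc(B3OC(C)(C)C(C)(C)O3)c(B3OC(C)(C)C(C)(C)O3)cc2[C@@H](c2ccc(OCc3ccccc3)c(OC(C(=O)OC)P(=O)(OCC(F)(F)F)OCC(F)(F)F)c2)[C@@H]1C(=O)OC | intermediate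
22 | 3,4-bis(benzyloxy)benzaldehyde | O=Cc1ccc(OCc2ccccc2)c(OCc2ccccc2)c1 | starting material
23 | dimethyl (1R,2S)-1-[4-(benzyloxy)-3-{[(1E)-2-[3,4-bis(benzyloxy)phenyl]-1-(methoxycarbonyl)ethenyl]oxy}phenyl]-6,7-bis(4,4,5,5-tetramethyl-1,3,2-dioxaborolan-2-yl)-1,2-dihydronaphthalene-2,3-dicarboxylate | COC(=O)C1=Cc2cc(B3OC(C)(C)C(C)(C)O3)c(B3OC(C)(C)C(C)(C)O3)cc2[C@@H](c2ccc(OCc3ccccc3)c(O/C(=C/c3ccc(OCc4ccccc4)c(OCc4ccccc4)c3)C(=O)OC)c2)[C@@H]1C(=O)OC | intermediate
24 | dimethyl (1R,2S)-1-[4-(benzyloxy)-3-{[(1E)-2-[3,4-bis(benzyloxy)phenyl]-1-(methoxycarbonyl)ethenyl]oxy}phenyl]-6,7-dihydroxy-1,2-dihydronaphthalene-2,3-dicarboxylate | COC(=O)C1=Cc2cc(O)c(O)cc2[C@@H](c2ccc(OCc3ccccc3)c(O/C(=C/c3ccc(OCc4ccccc4)c(OCc4ccccc4)c3)C(=O)OC)c2)[C@@H]1C(=O)OC | intermediate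
25 | (1R,2S)-1-[4-(benzyloxy)-3-{[(1E)-2-[3,4-bis(benzyloxy)phenyl]-1-carboxyethenyl]oxy}phenyl]-6,7-dihydroxy-1,2-dihydronaphthalene-2,3-dicarboxylic acid | O=C(O)C1=Cc2cc(O)c(O)cc2[C@@H](c2ccc(OCc3ccccc3)c(O/C(=C/c3ccc(OCc4ccccc4)c(OCc4ccccc4)c3)C(=O)O)c2)[C@@H]1C(=O)O | intermediate
26 | (1R,2S)-1-[3-{[(1E)-1-carboxy-2-(3,4-dihydroxyphenyl)ethenyl]oxy}-4-hydroxyphenyl]-6,7-dihydroxy-1,2-dihydronaphthalene-2,3-dicarboxylic acid | O=C(O)C1=Cc2cc(O)c(O)cc2[C@@H](c2ccc(O)c(O/C(=C/c3ccc(O)c(O)c3)C(=O)O)c2)[C@@H]1C(=O)O | target

## Step count and least certain steps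

Total: 16 steps. Longest linear sequence: 15 steps (steps 1–10 and 12–16, from 1 to 26); step 11 prepares reagent 20.

**Step 9 (key step).** The cobaltacycle may be intercepted by a second molecule of diyne, or by its enyne end, faster than by the bulky diborylalkyne, leading to oligomerisation. Self-trimerisation of 16 and protodeborylation at 110 °C in the presence of the phenol are further drains. Fallback, setting out from 14 and returning at 17: the two alkynyl silanes of 14 would be removed selectively with catalytic AgNO3 in aqueous acetone, keeping the aryl silyl ether, to give the terminal diyne F1. Cocyclisation of F1 with CpCo(CO)2 under irradiation in bis(trimethylsilyl)acetylene as co-solvent, the classical and least hindered partner, should give the 6,7-bis(trimethylsilyl)dihydronaphthalene F2. Double ipso-iododesilylation with ICl at low temperature would give the 6,7-diiodide F3. Borylation with bis(pinacolato)diboron, PdCl2(dppf) and KOAc would give the silyl-protected bis-boronate F4, and Bu4NF/AcOH would then free the phenol to rejoin the route at 17.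

**Step 6.** Enolisation may occur partly at the methine, the ynal may suffer conjugate addition or oligomerisation under the amide base, the liberated methoxide may strip silyl groups, and the E1cB opening may give a poor E/Z ratio because the alkynyl group is small. Fallback, setting out from 10 and returning at 14: formylation of the methylene of 10 (LiN(iPr)2, methyl formate) would give the hydroxymethylene succinate F5. Triflation of its tetramethylammonium enolate with Tf2O (non-chelating, so the oxygen sits trans to the ester) would give the E-enol triflate F6. Sonogashira coupling of F6 with 5 (PdCl2(PPh3)2, CuI, Et3N) proceeds with retention and would deliver 14 directly, without the half-ester.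

**Step 13.** The alpha-aryloxy group may weaken the kinetic preference, or the adducts may equilibrate, so that geometric selectivity is lost and the thermodynamically preferred Z-enol ether (ring D trans to the ester) predominates. Fallback, setting out from 21 and returning at 23: the Z-rich material, the Z isomer F7, would not be discarded. Energy-transfer photocatalysis (fac-Ir(ppy)3, blue light, MeCN) selectively excites the planar, conjugated Z isomer F7. The E isomer 23 has ring D twisted out of conjugation by the cis ester, is a poorer triplet acceptor and should accumulate in the photostationary mixture.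

**Step 16.** The triacid may be poorly soluble at −78 °C, so that debenzylation is incomplete; warming to compensate risks geometric isomerisation or cleavage of the enol ether, and C-benzylation of the catechols if the scavenger is outrun. Fallback, setting out from 24 and returning at 26: the order of the last two operations is reversed. The soluble triester 24 is debenzylated first with BCl3/C6HMe5 at −78 °C to the pentaphenol trimethyl ester F8, and F8 is then saponified with LiOH in degassed aqueous THF under argon and acidified to give 26.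

## Further compounds

F1 | step 9 | dimethyl (2E)-2-(prop-2-yn-1-ylidene)-3-[(1S)-1-{4-(benzyloxy)-3-[(triisopropylsilyl)oxy]phenyl}prop-2-yn-1-yl]butanedioate (both epimers at the succinate methine) | C#C[C@@H](c1ccc(OCc2ccccc2)c(O[Si](C(C)C)(C(C)C)C(C)C)c1)C(C(=O)OC)/C(C(=O)OC)=C\C#C
F2 | step 9 | dimethyl (1R)-1-{4-(benzyloxy)-3-[(triisopropylsilyl)oxy]phenyl}-6,7-bis(trimethylsilyl)-1,2-dihydronaphthalene-2,3-dicarboxylate (both C2 epimers) | COC(=O)C1=Cc2cc([Si](C)(C)C)c([Si](C)(C)C)cc2[C@@H](c2ccc(OCc3ccccc3)c(O[Si](C(C)C)(C(C)C)C(C)C)c2)C1C(=O)OC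
F3 | step 9 | dimethyl (1R)-1-{4-(benzyloxy)-3-[(triisopropylsilyl)oxy]phenyl}-6,7-diiodo-1,2-dihydronaphthalene-2,3-dicarboxylate (both C2 epimers) | COC(=O)C1=Cc2cc(I)c(I)cc2[C@@H](c2ccc(OCc3ccccc3)c(O[Si](C(C)C)(C(C)C)C(C)C)c2)C1C(=O)OC
F4 | step 9 | dimethyl (1R)-1-{4-(benzyloxy)-3-[(triisopropylsilyl)oxy]phenyl}-6,7-bis(4,4,5,5-tetramethyl-1,3,2-dioxaborolan-2-yl)-1,2-dihydronaphthalene-2,3-dicarboxylate (both C2 epimers) | COC(=O)C1=Cc2cc(B3OC(C)(C)C(C)(C)O3)c(B3OC(C)(C)C(C)(C)O3)cc2[C@@H](c2ccc(OCc3ccccc3)c(O[Si](C(C)C)(C(C)C)C(C)C)c2)C1C(=O)OC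
F5 | step 6 | dimethyl 2-(hydroxymethylidene)-3-[(1R)-1-{4-(benzyloxy)-3-[(triisopropylsilyl)oxy]phenyl}-3-(trimethylsilyl)prop-2-yn-1-yl]butanedioate (enol form; both epimers at the succinate methine) | C[Si](C)(C)C#C[C@@H](c1ccc(OCc2ccccc2)c(O[Si](C(C)C)(C(C)C)C(C)C)c1)C(C(=O)OC)C(C(=O)OC)=CO
F6 | step 6 | dimethyl (2E)-2-({[(trifluoromethyl)sulfonyl]oxy}methylidene)-3-[(1R)-1-{4-(benzyloxy)-3-[(triisopropylsilyl)oxy]phenyl}-3-(trimethylsilyl)prop-2-yn-1-yl]butanedioate (both epimers at the succinate methine) | C[Si](C)(C)C#C[C@@H](c1ccc(OCc2ccccc2)c(O[Si](C(C)C)(C(C)C)C(C)C)c1)C(C(=O)OC)/C(C(=O)OC)=C\OS(=O)(=O)C(F)(F)F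
F7 | step 13 | dimethyl (1R,2S)-1-[4-(benzyloxy)-3-{[(1Z)-2-[3,4-bis(benzyloxy)phenyl]-1-(methoxycarbonyl)ethenyl]oxy}phenyl]-6,7-bis(4,4,5,5-tetramethyl-1,3,2-dioxaborolan-2-yl)-1,2-dihydronaphthalene-2,3-dicarboxylate | COC(=O)C1=Cc2cc(B3OC(C)(C)C(C)(C)O3)c(B3OC(C)(C)C(C)(C)O3)cc2[C@@H](c2ccc(OCc3ccccc3)c(O/C(=C\c3ccc(OCc4ccccc4)c(OCc4ccccc4)c3)C(=O)OC)c2)[C@@H]1C(=O)OC
F8 | step 16 | dimethyl (1R,2S)-1-[3-{[(1E)-2-(3,4-dihydroxyphenyl)-1-(methoxycarbonyl)ethenyl]oxy}-4-hydroxyphenyl]-6,7-dihydroxy-1,2-dihydronaphthalene-2,3-dicarboxylate | COC(=O)C1=Cc2cc(O)c(O)cc2[C@@H](c2ccc(O)c(O/C(=C/c3ccc(O)c(O)c3)C(=O)OC)c2)[C@@H]1C(=O)OC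
A1 | alternative 1 | 2-(3-isopropoxy-4-methoxybenzyl)-4,5-dimethoxybenzaldehyde | COc1ccc(Cc2cc(OC)c(OC)cc2C=O)cc1OC(C)C
A2 | alternative 1 | dimethyl fumarate | COC(=O)/C=C/C(=O)OC
A3 | alternative 1 | dimethyl 4-hydroxy-1-(3-isopropoxy-4-methoxyphenyl)-6,7-dimethoxy-1,2,3,4-tetrahydronaphthalene-2,3-dicarboxylate (1-aryl cis to 4-hydroxyl; 2,3-esters trans; C1 and C2 as in 26) | COC(=O)[C@H]1[C@@H](O)c2cc(OC)c(OC)cc2[C@@H](c2ccc(OC)c(OC(C)C)c2)[C@@H]1C(=O)OC
A4 | alternative 2 | dimethyl (2E)-2-{2-[(3-isopropoxy-4-oxocyclohexa-2,5-dien-1-ylidene)methyl]-4,5-dimethoxybenzylidene}butanedioate | COC(=O)C/C(C(=O)OC)=C\c1cc(OC)c(OC)cc1C=C1C=CC(=O)C(OC(C)C)=C1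
A5 | alternative 2 | dimethyl (1R,2S)-1-(4-hydroxy-3-isopropoxyphenyl)-6,7-dimethoxy-1,2-dihydronaphthalene-2,3-dicarboxylate | COC(=O)C1=Cc2cc(OC)c(OC)cc2[C@@H](c2ccc(O)c(OC(C)C)c2)[C@@H]1C(=O)OC
A6 | alternative 3 | dimethyl (2S)-2-{bis[3-(benzyloxy)-4-methoxyphenyl]methyl}-3-(hydroxymethylidene)butanedioate | COc1ccc(cc1OCc1ccccc1)C(c1ccc(OC)c(OCc2ccccc2)c1)[C@H](C(=O)OC)C(C(=O)OC)=CO
A7 | alternative 3 | dimethyl (1R,2S)-7-(benzyloxy)-1-[3-(benzyloxy)-4-methoxyphenyl]-6-methoxy-1,2-dihydronaphthalene-2,3-dicarboxylate | COC(=O)C1=Cc2cc(OC)c(OCc3ccccc3)cc2[C@@H](c2ccc(OC)c(OCc3ccccc3)c2)[C@@H]1C(=O)OC
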